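The route rests on disconnecting the dihydropyran ring (O1, C2, C3, C4, C4a, C8a) across O1–C2 and C3–C4. Atoms O1/C8a/C4a/C4 are read as a latent o-quinone methide of the phloroglucinol-type A ring, and C2–C3 as the enamine of a B-ring arylacetaldehyde. One aminocatalytic oxa-[4+2] annulation joins the two arenes, closes the pyran ring and sets C3; its precursors are an acyclic sulfone and an aldehyde. C2 emerges as a lactol carbon that is then deoxygenated. The 2'-OH/3'-prenyl pair of ring B travels as a 1,1-dimethylpropargyl ether and is unveiled late by semi-hydrogenation and aromatic Claisen rearrangement.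

Key step: step 6

Remark: the configuration at C3 is assigned with the usual steric-shielding model of diarylprolinol silyl ether enamines, applied to the (R)-catalyst C[Si](C)(C)OC(c1ccccc1)(c1ccccc1)[C@H]1CCCN1. Aldehydes 1 and 5 and both catalyst enantiomers are taken as commercial.

Step 1
Reactants: 1 2-hydroxy-4-methoxybenzaldehyde
Product: 2 4-methoxy-2-[(2-methylbut-3-yn-2-yl)oxy]benzaldehyde
Conditions: 3-chloro-3-methylbut-1-yne, DBU, CuCl2·2H2O (cat.), MeCN, 0 °C to rt
Reagents that add atoms: 3-chloro-3-methylbut-1-yne, CC(C)(Cl)C#C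
Why: copper-catalysed O-alkylation of a phenol with a tertiary propargylic chloride should tolerate the hindered, hydrogen-bonded salicylaldehyde hydroxyl; no stereocenter is formed.

Step 2
Reactants: 2 4-methoxy-2-[(2-methylbut-3-yn-2-yl)oxy]benzaldehyde
Product: 3 4-methoxy-1-(2-methoxyethenyl)-2-[(2-methylbut-3-yn-2-yl)oxy]benzene (E/Z mixture)
Conditions: Ph3P(CH2OMe)Cl, NaHMDS, THF, 0 °C to rt
Reagents that add atoms: (methoxymethyl)triphenylphosphonium chloride, COC[P+](c1ccccc1)(c1ccccc1)c1ccccc1.[Cl-]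
Why: Wittig olefination with the methoxymethylidene ylide should give the one-carbon homologated enol ether, whose geometry is irrelevant because both isomers hydrolyse to the same aldehyde.

Step 3
Reactants: 3 4-methoxy-1-(2-methoxyethenyl)-2-[(2-methylbut-3-yn-2-yl)oxy]benzene
Product: 4 2-{4-methoxy-2-[(2-methylbut-3-yn-2-yl)oxy]phenyl}acetaldehyde
Conditions: 2 M aq. HCl, THF, rt; used crude without delay
Reagents that add atoms: water, O
Why: acid-catalysed enol ether hydrolysis (C-protonation, capture by water, loss of methanol) should be much faster than ionisation of the tertiary propargyl aryl ether under these mild conditions.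

Step 4
Reactants: 5 2,4-dihydroxy-6-methoxybenzaldehyde
Product: 6 2-hydroxy-6-methoxy-4-[(triisopropylsilyl)oxy]benzaldehyde
Conditions: TIPSCl (1.05 equiv), imidazole, CH2Cl2, 0 °C
Reagents that add atoms: triisopropylsilyl chloride, CC(C)[Si](Cl)(C(C)C)C(C)C
Why: the 4-OH is the more acidic hydroxyl and is not tied up in the hydrogen bond to the formyl group, so silylation should be selective for it.

Step 5
Reactants: 6 2-hydroxy-6-methoxy-4-[(triisopropylsilyl)oxy]benzaldehyde
Product: 8 3-methoxy-2-{[(4-methylphenyl)sulfonyl]methyl}-5-[(triisopropylsilyl)oxy]phenol, via salicyl alcohol 7 (not isolated)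
Conditions: NaBH4, THF–EtOH, 0 °C; then p-TolSO2Na (3 equiv), AcOH–H2O, 0 °C to rt
Reagents that add atoms: sodium p-toluenesulfinate, Cc1ccc(cc1)S(=O)[O-].[Na+]
Why: borohydride reduction gives the electron-rich salicyl alcohol, which should ionise under mild acid to the benzylic cation/o-quinone methide and be captured at sulfur by excess sulfinate to give the bench-stable sulfone.

Step 6
Reactants: 4 2-{4-methoxy-2-[(2-methylbut-3-yn-2-yl)oxy]phenyl}acetaldehyde; 8 3-methoxy-2-{[(4-methylphenyl)sulfonyl]methyl}-5-[(triisopropylsilyl)oxy]phenol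
Product: 12 (3R)-5-methoxy-3-{4-methoxy-2-[(2-methylbut-3-yn-2-yl)oxy]phenyl}-7-[(triisopropylsilyl)oxy]-3,4-dihydro-2H-chromen-2-ol (C2 anomers), via o-quinone methide 9 (not isolated), via catalyst enamine 10 (not isolated), via 2-pyrrolidinylchroman 11 (not isolated)
Conditions: (R)-α,α-diphenylprolinol trimethylsilyl ether (20 mol %), Na2CO3 (powder), CHCl3, 0 °C; 8 (1.3 equiv) added in portions
Reagents that add atoms: none
Why: Carbonate converts sulfone 8 into the donor-stabilised o-quinone methide 9 by 1,4-elimination of sulfinate while aldehyde 4 condenses with the (R)-amine to the anti-(E)-enamine 10; the enamine β-carbon adds to the methide carbon of 9 (C3–C4 bond), the phenoxide closes onto the iminium carbon (O1–C2 bond) to give 11, and hydrolysis releases lactol 12 and the amine. The closest known reaction type is the aminocatalytic inverse-electron-demand oxa-Diels–Alder (formal [4+2]) of o-quinone methides with enolisable aldehydes. The pyran ring closes as a formal [4+2] heterocycloaddition, stepwise Michael addition followed by 6-exo-trig attack of the phenoxide oxygen on the iminium carbon. C3 is the only stereocenter that matters (C2 is removed in step 7) and is catalyst-controlled: the CPh2(OTMS) group shields one face of the enamine, so the methide should approach the Re face of the β-carbon and give 3R. The step needs C-alkylation of the enamine to outrun oligomerisation of 9 and N-alkylation of the free amine, which portionwise addition of 8 and the reversibility of amine addition to this donor-rich methide should secure; regiochemistry is fixed because only the methide carbon is electrophilic. Immediate capture of the new α-aryl aldehyde as the cyclic lactol should protect C3 from enamine-mediated racemisation.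

Step 7
Reactants: 12 (3R)-5-methoxy-3-{4-methoxy-2-[(2-methylbut-3-yn-2-yl)oxy]phenyl}-7-[(triisopropylsilyl)oxy]-3,4-dihydro-2H-chromen-2-ol
Product: 13 (3R)-5-methoxy-3-{4-methoxy-2-[(2-methylbut-3-yn-2-yl)oxy]phenyl}-7-[(triisopropylsilyl)oxy]-3,4-dihydro-2H-chromene
Conditions: Et3SiH (4 equiv), BF3·OEt2 (1.5 equiv), CH2Cl2, −78 °C
Reagents that add atoms: none
Why: ionic hydrogenation of a lactol, in which Lewis-acid ionisation of the anomeric hydroxyl gives the cyclic oxocarbenium ion that silane hydride reduces, should turn C2 into CH2 without opening the ring and without touching C3, provided hydride capture at low temperature is faster than loss of H3.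

Step 8
Reactants: 13 (3R)-5-methoxy-3-{4-methoxy-2-[(2-methylbut-3-yn-2-yl)oxy]phenyl}-7-[(triisopropylsilyl)oxy]-3,4-dihydro-2H-chromene
Product: 15 3-methoxy-6-{(3R)-5-methoxy-7-[(triisopropylsilyl)oxy]-3,4-dihydro-2H-chromen-3-yl}-2-(3-methylbut-2-en-1-yl)phenol, via 1,1-dimethylallyl ether 14 (not isolated)
Conditions: H2 (1 atm), Lindlar catalyst, quinoline, EtOAc, rt; filter; then xylenes, 130 °C
Reagents that add atoms: none
Why: Lindlar semi-hydrogenation should stop at the alkene, and the aryl 1,1-dimethylallyl ether 14 should then undergo aromatic Claisen [3,3] rearrangement into the only free ortho position (C3') with allyl inversion to the 3-methylbut-2-enyl group, tautomerisation restoring the 2'-phenol and C3 remaining untouched.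

Step 9
Reactants: 15 3-methoxy-6-{(3R)-5-methoxy-7-[(triisopropylsilyl)oxy]-3,4-dihydro-2H-chromen-3-yl}-2-(3-methylbut-2-en-1-yl)phenol
Product: 16 (3R)-3-[2-hydroxy-4-methoxy-3-(3-methylbut-2-en-1-yl)phenyl]-5-methoxy-3,4-dihydro-2H-chromen-7-ol
Conditions: TBAF, AcOH, THF, 0 °C
Reagents that add atoms: none
Why: fluoride cleavage of the aryl silyl ether, buffered with acetic acid to keep the electron-rich phenols protonated, should leave the prenyl group and the stereocenter unaffected.

Compound list
1 | 2-hydroxy-4-methoxybenzaldehyde | COc1ccc(C=O)c(O)c1 | starting material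
2 | 4-methoxy-2-[(2-methylbut-3-yn-2-yl)oxy]benzaldehyde | COc1ccc(C=O)c(OC(C)(C)C#C)c1 | intermediate
3 | 4-methoxy-1-(2-methoxyethenyl)-2-[(2-methylbut-3-yn-2-yl)oxy]benzene (E/Z mixture) | COC=Cc1ccc(OC)cc1OC(C)(C)C#C | intermediate
4 | 2-{4-methoxy-2-[(2-methylbut-3-yn-2-yl)oxy]phenyl}acetaldehyde | COc1ccc(CC=O)c(OC(C)(C)C#C)c1 | intermediate
5 | 2,4-dihydroxy-6-methoxybenzaldehyde | COc1cc(O)cc(O)c1C=O | starting material
6 | 2-hydroxy-6-methoxy-4-[(triisopropylsilyl)oxy]benzaldehyde | COc1cc(O[Si](C(C)C)(C(C)C)C(C)C)cc(O)c1C=O | intermediate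
7 | 2-(hydroxymethyl)-3-methoxy-5-[(triisopropylsilyl)oxy]phenol | COc1cc(O[Si](C(C)C)(C(C)C)C(C)C)cc(O)c1CO | intermediate
8 | 3-methoxy-2-{[(4-methylphenyl)sulfonyl]methyl}-5-[(triisopropylsilyl)oxy]phenol | COc1cc(O[Si](C(C)C)(C(C)C)C(C)C)cc(O)c1CS(=O)(=O)c1ccc(C)cc1 | intermediate
9 | 5-methoxy-6-methylidene-3-[(triisopropylsilyl)oxy]cyclohexa-2,4-dien-1-one | C=C1C(=O)C=C(O[Si](C(C)C)(C(C)C)C(C)C)C=C1OC | intermediate
10 | (2R)-2-[diphenyl(trimethylsilyloxy)methyl]-1-[(E)-2-{4-methoxy-2-[(2-methylbut-3-yn-2-yl)oxy]phenyl}ethenyl]pyrrolidine | C[Si](C)(C)OC(c1ccccc1)(c1ccccc1)[C@H]1CCCN1/C=C/c1ccc(OC)cc1OC(C)(C)C#C | intermediate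
11 | (3R)-2-{(2R)-2-[diphenyl(trimethylsilyloxy)methyl]pyrrolidin-1-yl}-5-methoxy-3-{4-methoxy-2-[(2-methylbut-3-yn-2-yl)oxy]phenyl}-7-[(triisopropylsilyl)oxy]-3,4-dihydro-2H-chromene (C2 epimers) | COc1cc(O[Si](C(C)C)(C(C)C)C(C)C)cc2c1C[C@H](c1ccc(OC)cc1OC(C)(C)C#C)C(N1CCC[C@@H]1C(c1ccccc1)(c1ccccc1)O[Si](C)(C)C)O2 | intermediate
12 | (3R)-5-methoxy-3-{4-methoxy-2-[(2-methylbut-3-yn-2-yl)oxy]phenyl}-7-[(triisopropylsilyl)oxy]-3,4-dihydro-2H-chromen-2-ol (C2 anomers) | COc1cc(O[Si](C(C)C)(C(C)C)C(C)C)cc2c1C[C@H](c1ccc(OC)cc1OC(C)(C)C#C)C(O)O2 | intermediate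
13 | (3R)-5-methoxy-3-{4-methoxy-2-[(2-methylbut-3-yn-2-yl)oxy]phenyl}-7-[(triisopropylsilyl)oxy]-3,4-dihydro-2H-chromene | COc1cc(O[Si](C(C)C)(C(C)C)C(C)C)cc2c1C[C@H](c1ccc(OC)cc1OC(C)(C)C#C)CO2 | intermediate
14 | (3R)-5-methoxy-3-{4-methoxy-2-[(2-methylbut-3-en-2-yl)oxy]phenyl}-7-[(triisopropylsilyl)oxy]-3,4-dihydro-2H-chromene | COc1cc(O[Si](C(C)C)(C(C)C)C(C)C)cc2c1C[C@H](c1ccc(OC)cc1OC(C)(C)C=C)CO2 | intermediate
15 | 3-methoxy-6-{(3R)-5-methoxy-7-[(triisopropylsilyl)oxy]-3,4-dihydro-2H-chromen-3-yl}-2-(3-methylbut-2-en-1-yl)phenol | COc1cc(O[Si](C(C)C)(C(C)C)C(C)C)cc2c1C[C@H](c1ccc(OC)c(CC=C(C)C)c1O)CO2 | intermediate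
16 | (3R)-3-[2-hydroxy-4-methoxy-3-(3-methylbut-2-en-1-yl)phenyl]-5-methoxy-3,4-dihydro-2H-chromen-7-ol | COc1cc(O)cc2c1C[C@H](c1ccc(OC)c(CC=C(C)C)c1O)CO2 | target

Total step count: 9. Longest linear sequence: 7 steps (steps 1, 2, 3, 6, 7, 8, 9).

Steps most likely to fail

Step 6. The risks are poor facial selectivity or racemisation at C3 through re-formation of the enamine, oligomerisation of the o-quinone methide, and loss of the catalyst by N-alkylation. The fallback replaces catalyst control by a stoichiometric oxazolidinone auxiliary and closes the ring by C–O bond formation. It sets out from 4: Pinnick oxidation (NaClO2, NaH2PO4, 2-methylbut-2-ene) should give the arylacetic acid F1. Pivaloyl chloride/Et3N converts it into the mixed pivalic anhydride F2, which acylates lithiated (R)-4-benzyloxazolidin-2-one to give the imide F3. The sodium enolate of F3 (NaHMDS, 2.2 equiv, THF, −78 °C; the second equivalent unmasks 9 from 8) should be alkylated at the methide carbon on the face opposite the benzyl group, giving the (R)-configured alkylated imide F4. LiBH4 reduction releases the auxiliary and gives the phenol–primary alcohol diol F5, and Mitsunobu cyclisation (PPh3, DIAD, THF) closes O1–C2 and comes back to the route at 13.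

Step 7. The risks are loss of configuration at C3 by elimination of the oxocarbenium ion to the 4H-chromene and reprotonation, and Lewis-acid cleavage of the tertiary propargyl ether. The fallback avoids the cation altogether. It sets out from 12: NaBH4 (EtOH, 0 °C) reduces the open hydroxy-aldehyde tautomer to the diol F6 (the same structure as F5), and Mitsunobu cyclisation (PPh3, DIAD) re-forms the O1–C2 bond and comes back to the route at 13.

Step 5. The risks are Friedel–Crafts self-condensation of the very electron-rich benzylic cation, over-reduction to the methyl compound, and acid-reversible sulfone formation. The fallback uses a different o-quinone methide precursor made without any acid. It sets out from 6: reductive amination with dimethylamine and NaBH(OAc)3 should give the Mannich base F7, and N-methylation with MeI in Et2O gives the trimethylammonium iodide F8. F8 takes the place of 8 in step 6, where carbonate expels trimethylamine to give 9, and the route is rejoined at 12.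

Further compounds
F1 | step 6 | 2-{4-methoxy-2-[(2-methylbut-3-yn-2-yl)oxy]phenyl}acetic acid | COc1ccc(CC(=O)O)c(OC(C)(C)C#C)c1
F2 | step 6 | 2-{4-methoxy-2-[(2-methylbut-3-yn-2-yl)oxy]phenyl}acetic pivalic anhydride | COc1ccc(CC(=O)OC(=O)C(C)(C)C)c(OC(C)(C)C#C)c1
F3 | step 6 | (4R)-4-benzyl-3-(2-{4-methoxy-2-[(2-methylbut-3-yn-2-yl)oxy]phenyl}acetyl)-1,3-oxazolidin-2-one | COc1ccc(CC(=O)N2[C@H](Cc3ccccc3)COC2=O)c(OC(C)(C)C#C)c1
F4 | step 6 | (4R)-4-benzyl-3-[(2R)-3-{2-hydroxy-6-methoxy-4-[(triisopropylsilyl)oxy]phenyl}-2-{4-methoxy-2-[(2-methylbut-3-yn-2-yl)oxy]phenyl}propanoyl]-1,3-oxazolidin-2-one | COc1cc(O[Si](C(C)C)(C(C)C)C(C)C)cc(O)c1C[C@H](c1ccc(OC)cc1OC(C)(C)C#C)C(=O)N1[C@H](Cc2ccccc2)COC1=O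
F5 | step 6 | 2-[(2R)-3-hydroxy-2-{4-methoxy-2-[(2-methylbut-3-yn-2-yl)oxy]phenyl}propyl]-3-methoxy-5-[(triisopropylsilyl)oxy]phenol | COc1cc(O[Si](C(C)C)(C(C)C)C(C)C)cc(O)c1C[C@H](c1ccc(OC)cc1OC(C)(C)C#C)CO
F6 | step 7 | 2-[(2R)-3-hydroxy-2-{4-methoxy-2-[(2-methylbut-3-yn-2-yl)oxy]phenyl}propyl]-3-methoxy-5-[(triisopropylsilyl)oxy]phenol | COc1cc(O[Si](C(C)C)(C(C)C)C(C)C)cc(O)c1C[C@H](c1ccc(OC)cc1OC(C)(C)C#C)CO
F7 | step 5 | 2-[(dimethylamino)methyl]-3-methoxy-5-[(triisopropylsilyl)oxy]phenol | COc1cc(O[Si](C(C)C)(C(C)C)C(C)C)cc(O)c1CN(C)C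
F8 | step 5 | {2-hydroxy-6-methoxy-4-[(triisopropylsilyl)oxy]phenyl}-N,N,N-trimethylmethanaminium iodide | COc1cc(O[Si](C(C)C)(C(C)C)C(C)C)cc(O)c1C[N+](C)(C)C.[I-]
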